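The process chemist who held the next slot asked me whether this flask, with D and J charged equal, needed more J or a longer time before its D was gone.

| setting | winter | spring | dawn | flask |
|---|---|---|---|---|
| D | 0.15 M | 0.22 M | 0.30 M | 0.30 M |
| J | 0.30 M | 0.30 M | 0.15 M | 0.300 M |
| E | 3.9 mol% | 3.9 mol% | 3.9 mol% | 3.9 mol% |
| remark | run made earlier | run made earlier | run made earlier |  |
| time |  |  |  | 10 d |

| run | time / d | G / % | D / % |
|---|---|---|---|
| winter | 0.833 | 0 | 3.5 |
| winter | 1.25 | 0 | 1.0 |
| winter | 2.00 | 0 | 0.6 |
| winter | 4.00 | 0 | 0.1 |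
| winter | 6.00 | 1.0 | 0 |
| winter | 10.0 | 2.0 | 1.6 |
| spring | 0.833 | 0 | 10.8 |
| spring | 1.25 | 0 | 3.6 |
| spring | 2.00 | 0.2 | 0.1 |
| spring | 4.00 | 2.3 | 0.2 |
| spring | 6.00 | 2.1 | 2.1 |
| spring | 10.0 | 1.5 | 1.4 |
| dawn | 0.833 | 1.5 | 50.6 |
| dawn | 2.50 | 15.8 | 34.8 |
| dawn | 5.00 | 36.9 | 12.7 |
| dawn | 8.00 | 46.6 | 3.8 |
| dawn | 10.0 | 49.2 | 1.2 |

(readings scatter by 1 percentage point)

- the average divides the monomer in chains by the number of chains begun, living and dead together
- the earlier runs do not show the number of chains; that part of a forecast is a guess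

- average number of monomer units in a chain (chains begun, living or dead) at 10 d
- part of the D that has reacted at 10 d

The dawn run, with J at half of D, ended at 49.2% G, while the spring run, with J above D, ended at 1.5% G, so I took J to remove D one to one. The winter reading of 3.5% D at 0.833 d, put into the second-order law for unequal charges, gave a constant of 0.898 M⁻¹ h⁻¹. That is a reading with its scatter; the forecast's own fit gave about 20 /M/d, a figure in days, not hours.

I then counted turnovers: the constant times the charge of J times the time, the second-order Damköhler number, 64.7. With equal charges that loss leaves one part in one plus the count, 1.52% of the D. Polymerisation takes D besides, but I took this as an estimate of the D left, not a bound, since the constant came from one scattered reading. I therefore charged no more J and kept 10 d. The chains I could not count.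

The forecast gave dp 2.5 (range 1.3 to 6) and c 99.7% (range 98% to 100%), adding: “The chain count is a guess.” My estimate put c near 98.5%, which is not its number.

The flask gave dp 25.3, ten times the forecast, and c 99.7%.

    D + Q → Z + G (k = 0.0147 M⁻¹ h⁻¹)
    D + Z → G + Z, rate k2*[Z]*[D] (k = 13.7 M⁻¹ h⁻¹)
    J + D → X (k = 0.784 M⁻¹ h⁻¹)
    E ⇌ Q (K = 2.25, k = 0.158 h⁻¹)

This flask kept 0.304% of its D at 10.0 d, less than my estimate of 1.52%. At 0.165 d D had a half-life of 0.24 d by J, far shorter than the 6.5 d of Q by D at the charged concentrations. At 10.0 d this flask still held Q at 0.00782 M, with Z at 4.01 × 10⁻⁴ M and G at 3.38%. The neighbour with 9.8 mol% of E has the same charges of D and J, so the same count 64.7 and estimate 1.52%. Computed, it kept 0.035% of its D, with c >99.9% and dp 21.2.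

The runs are calculated with made-up constants; scatter was added.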